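The numbers are those of an exercise, and the outcome is calculated.

You asked for a quick number, so start from what stays over in this flask: undissolved solid substrate, 0.30 M charged against a solubility of 13 mM.

solid substrate 0.30 M; reagent 0.950 equiv; second substrate 2.00 equiv (in portions, 2); protic impurity 0.0900 M; time 15 h; the portions of second substrate follow each other after 2.0 min, the first at the start

    solid substrate ⇌ starting material, rate k1*(cs1 - [starting material]) while solid is left; crystals form when [starting material] > cs1 (cs1 = 13 mM, k1 = 0.093 min⁻¹)
    second substrate + protic impurity → quenched substrate (k2 = 7.2 M⁻¹ min⁻¹)
    starting material + reagent ⇌ target (K3 = 3.1 M⁻¹, k3 = 0.070 M⁻¹ min⁻¹)
    second substrate + reagent ⇌ second product (K4 = 0.099 M⁻¹, k4 = 0.0023 M⁻¹ min⁻¹)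

- solid, in amounts per volume of the solution: solid substrate
- at the start none of the solid substrate is in solution
- what has only dissolved of solid substrate counts as not reacted
- the reaction counts as stopped when no species that holds the solid substrate changes by six tenths of a point or more over the second half of the time
- starting material means what is dissolved; the solid is not counted in it
- run time (flask): 15 h

- the state of affairs at 15 h: stopped, and by what, or still going (for what has run out or reacted, a solid counts together with what of it has only dissolved) (forward and back rates have come level / it is still moving / the reagent has run out first / all of the solid substrate has reacted)
- part of the solid substrate that has turned into other species by 15 h (what has only dissolved does not count)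
- amount of target at 15 h, in percent of the solid substrate charged
- amount of starting material at 15 h, in percent of the solid substrate charged

Divide the forward rate of the step to target by its back rate, and time drops out. Set that quotient to one while solid stands and starting material sits at its solubility. Target over free reagent then equals the equilibrium constant 3.1 M⁻¹ times the solubility: the capped ratio ρ, 0.0403.

Now balance the reagent over its forms. The protic impurity takes its share of second substrate first, since at its charged concentration second substrate has a half-life of 1.07 min against it, shorter than the 18 h toward second product. Take 0.510 M of second substrate as free. Second product over free reagent is then 0.0505, so target's share of the reagent is 0.0369.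

Expect level rates: the forward half-life of starting material, 0.58 h, and the back half-life of second product, 0.497 h, are both shorter than 15 h. This is thermodynamic control, not kinetic. My number: target and conversion 3.51%, starting material 4.33%.

The forecast says forward and back rates have come level, with conversion 3.5%, target 3.5% and starting material 4.33%, noting that “Both reversible steps relax in about 45 min”.

The simulation gives forward and back rates have come level, with conversion 3.51%, target 3.51% and starting material 4.33%.

In this flask the relaxation half-life of the step to target, 0.276 h at 15.0 h, is shorter than the 15 h of the run, and target reads 3.51% at 7.50 h and 3.51% at 150 h. Target over free reagent at the end reads 0.0403, beside ρ of 0.0403. Carry the same share to the neighbour with 2.40 equiv of reagent: it gives 8.87%, and that flask, with 86.8% of its solid still standing, holds target at 8.89%.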